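## Retrosynthetic overview

1. The target comes from a coupled epoxide by one acid step: water opens the 3β,4β-epoxide at C3 (giving the trans 3α,4β-diol) and the C11 silyl ether falls off.
2. The C7–C8 bond is made by an asymmetric Nozaki–Hiyama–Kishi coupling of a ring alkenyl triflate (C1–C7, C5 angelate in place) with a C8–C11 aldehyde (C10 angelate in place).
3. The ring triflate comes from (S)-carvone: α′-oxygenation (C6), Luche reduction (C5), directed epoxidation (C3/C4), angeloylation, ozonolysis and enol triflation of the isopropenyl group, then C6 inversion by oxidation and selectride reduction.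
4. The aldehyde comes from 2-methylbut-3-en-2-ol: silylation, ozonolysis, Brown allylation (C10), angeloylation, ozonolysis.
5. Rings: the cyclohexane is carried intact from carvone and no carbocycle is formed. The only ring made is the temporary oxirane (step 3), opened in step 16.

Locants used in the names: ring C1–C6 (C1 carries the side chain, C4 the methyl), side chain C7(=C14H2)–C8–C9–C10–C11. β is the ring face of the C1 side chain, α the other face. Target: 1R,3S,4R,5S,6S,8R,10R.

Assumption: the (S)-enantiomer of the Kishi oxazoline–sulfonamide ligand is taken as the one that sends the alkenyl group to the Si face of aldehyde 23 (giving 8R); if a model coupling shows the opposite, its antipode is used.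

## Route

Step 1
Reactants: 1 (S)-(+)-carvone
Product: 4 6α-(triethylsilyloxy)carvone [(5R,6R)-2-methyl-5-(prop-1-en-2-yl)-6-(triethylsilyloxy)cyclohex-2-en-1-one; silyloxy trans to isopropenyl], via lithium dienolate 2 (not isolated), via silyl dienol ether 3 (not isolated)
Conditions: LiN(iPr)2 (LDA), THF, −78 °C; TESCl, −78 → 0 °C; then mCPBA, hexane, −15 °C
Reagents that add atoms: chlorotriethylsilane CC[Si](Cl)(CC)CC; mCPBA O=C(OO)c1cccc(Cl)c1
Why: Kinetic α′-deprotonation and O-silylation give the cross-conjugated dienol ether, and Rubottom oxidation attacks its enol double bond anti to the neighbouring isopropenyl group with silyl shift to the new oxygen, so C6–O is set trans (α) to the C1 substituent.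

Step 2
Reactants: 4 6α-(triethylsilyloxy)carvone
Product: 5 5β-hydroxy-6α-(triethylsilyloxy) allylic alcohol [(1R,5R,6R)-2-methyl-5-(prop-1-en-2-yl)-6-(triethylsilyloxy)cyclohex-2-en-1-ol]
Conditions: NaBH4, CeCl3·7H2O, MeOH, −78 °C
Reagents that add atoms: none
Why: Luche 1,2-reduction with axial hydride delivery from the α face, as in carvone → cis-carveol, sets C5 with the hydroxyl β (cis to the C1 substituent, trans to the 6-silyloxy group).

Step 3
Reactants: 5 5β-hydroxy-6α-(triethylsilyloxy) allylic alcohol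
Product: 6 3β,4β-epoxy-5β-ol [1β-isopropenyl-4-methyl-6α-(triethylsilyloxy)-3β,4β-epoxycyclohexan-5β-ol]
Conditions: VO(acac)2 (2 mol %), t-BuOOH, CH2Cl2, 0 → 25 °C
Reagents that add atoms: tert-butyl hydroperoxide CC(C)(C)OO
Why: Hydroxyl-directed vanadium-catalysed epoxidation delivers oxygen syn to the 5β-OH (setting C3 and C4 as the β-epoxide) and leaves the isolated isopropenyl alkene untouched.

Step 4
Reactants: 6 3β,4β-epoxy-5β-ol
Product: 7 5β-angelate of 6 [5β-((2Z)-2-methylbut-2-enoyloxy)-3β,4β-epoxy-6α-(triethylsilyloxy)-1β-isopropenyl-4-methylcyclohexane]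
Conditions: angelic acid, 2,4,6-trichlorobenzoyl chloride, Et3N, toluene, 25 °C; filter; then 6, toluene, 80 °C
Reagents that add atoms: angelic acid [(2Z)-2-methylbut-2-enoic acid] C/C=C(/C)C(=O)O
Why: Yamaguchi-type mixed-anhydride esterification of the only free hydroxyl, run without DMAP so that the Z (angelate) double bond does not isomerise to tiglate; no stereocentre changes.

Step 5
Reactants: 7 5β-angelate of 6
Product: 9 methyl ketone [1β-acetyl analogue of 7], via ozonide 8 (not isolated)
Conditions: O3 (1.0 equiv), CH2Cl2, −78 °C; then PPh3, −78 → 25 °C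
Reagents that add atoms: ozone [O-][O+]=O
Why: Ozonolysis cleaves the electron-rich 1,1-disubstituted alkene much faster than the conjugated angelate alkene (the selectivity that spares the enone of carvone), and phosphine reduction of the ozonide gives the ketone.

Step 6
Reactants: 9 methyl ketone
Product: 11 alkenyl triflate [1β-(1-(trifluoromethylsulfonyloxy)ethenyl) analogue of 7], via potassium enolate 10 (not isolated)
Conditions: KN(SiMe3)2 (KHMDS, 1.05 equiv), THF, −78 °C; PhNTf2, −78 °C
Reagents that add atoms: N-phenylbis(trifluoromethanesulfonimide) O=S(=O)(N(c1ccccc1)S(=O)(=O)C(F)(F)F)C(F)(F)F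
Why: Kinetic enolisation on the CH3 side of the methyl ketone and O-triflation (enol triflate formation) give the 2-substituted alkenyl triflate; the ketone is far more acidic than the ester and C1 is not deprotonated.

Step 7
Reactants: 11 alkenyl triflate
Product: 12 6α-alcohol [alkenyl triflate with free 6α-OH, 5β-angelate, 3β,4β-epoxide]
Conditions: HF·pyridine, pyridine, THF, 0 °C
Reagents that add atoms: none
Why: Pyridine-buffered HF cleaves the secondary triethylsilyl ether (desilylation) while epoxide, alkenyl triflate and angelate survive.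

Step 8
Reactants: 12 6α-alcohol
Product: 13 6-ketone [alkenyl triflate with C6 carbonyl, 5β-angelate, 3β,4β-epoxide]
Conditions: Dess–Martin periodinane, pyridine, CH2Cl2, 0 → 25 °C
Reagents that add atoms: none
Why: Dess–Martin oxidation of the single free secondary alcohol under buffered, non-enolising conditions.

Step 9
Reactants: 13 6-ketone
Product: 14 6β-alcohol [alkenyl triflate with 6β-OH cis to the C1 substituent and to the 5β-angelate]
Conditions: LiBH(s-Bu)3 (L-selectride, 1.1 equiv), THF, −78 °C; AcOH quench at −78 °C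
Reagents that add atoms: none
Why: Bulky-hydride reduction in which hydride enters equatorially from the α face, anti to the equatorial β substituents at C1 and C5 and away from the β-epoxide oxygen, giving the axial 6β-alcohol, a net inversion of C6.

Step 10
Reactants: 15 2-methylbut-3-en-2-ol
Product: 16 triethyl[(2-methylbut-3-en-2-yl)oxy]silane
Conditions: TESOTf, 2,6-lutidine, CH2Cl2, 0 °C
Reagents that add atoms: triethylsilyl triflate CC[Si](CC)(CC)OS(=O)(=O)C(F)(F)F
Why: Silylation of the tertiary alcohol with the reactive silyl triflate (silyl ether formation).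

Step 11
Reactants: 16 triethyl[(2-methylbut-3-en-2-yl)oxy]silane
Product: 18 2-methyl-2-(triethylsilyloxy)propanal, via ozonide 17 (not isolated)
Conditions: O3, CH2Cl2, −78 °C; then PPh3, −78 → 25 °C
Reagents that add atoms: ozone [O-][O+]=O
Why: Ozonolysis of the vinyl group with reductive work-up gives the α-silyloxy aldehyde.

Step 12
Reactants: 18 2-methyl-2-(triethylsilyloxy)propanal
Product: 20 (3R)-2-methyl-2-(triethylsilyloxy)hex-5-en-3-ol, via borinate ester 19 (not isolated)
Conditions: B-allyldiisopinocampheylborane from (−)-α-pinene (preformed salt-free solution), Et2O, −78 °C; then NaOH, H2O2, 0 → 25 °C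
Reagents that add atoms: B-allyldiisopinocampheylborane [Ipc groups from (−)-α-pinene] C=CCB([C@H]1C[C@H]2C[C@@H]([C@@H]1C)C2(C)C)[C@H]1C[C@H]2C[C@@H]([C@@H]1C)C2(C)C
Why: Brown asymmetric allylboration through a chair six-membered transition state; this reagent adds allyl to the Re face of the aldehyde and sets C10 as R under reagent control.

Step 13
Reactants: 20 (3R)-2-methyl-2-(triethylsilyloxy)hex-5-en-3-ol
Product: 21 (3R)-2-methyl-2-(triethylsilyloxy)hex-5-en-3-yl (2Z)-2-methylbut-2-enoate
Conditions: angelic acid, 2,4,6-trichlorobenzoyl chloride, Et3N, toluene, 25 °C; filter; then 20, toluene, 80 °C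
Reagents that add atoms: angelic acid [(2Z)-2-methylbut-2-enoic acid] C/C=C(/C)C(=O)O
Why: Yamaguchi-type mixed-anhydride esterification without DMAP acylates the secondary alcohol with retention of the Z geometry; C10 is untouched.

Step 14
Reactants: 21 (3R)-2-methyl-2-(triethylsilyloxy)hex-5-en-3-yl (2Z)-2-methylbut-2-enoate
Product: 23 (3R)-4-methyl-1-oxo-4-(triethylsilyloxy)pentan-3-yl (2Z)-2-methylbut-2-enoate, via ozonide 22 (not isolated)
Conditions: O3 (1.0 equiv), CH2Cl2, −78 °C; then PPh3, −78 → 25 °C; used at once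
Reagents that add atoms: ozone [O-][O+]=O
Why: Ozonolysis of the terminal vinyl group, which reacts far faster than the electron-poor angelate alkene, gives the β-acyloxy aldehyde.

Step 15
Reactants: 14 6β-alcohol alkenyl triflate; 23 (3R)-4-methyl-1-oxo-4-(triethylsilyloxy)pentan-3-yl (2Z)-2-methylbut-2-enoate
Product: 24 coupled epoxide [(8R,10R)-5β,10-bis(angeloyloxy)-3β,4β-epoxy-11-(triethylsilyloxy)bisabol-7(14)-ene-6β,8-diol]
Conditions: CrCl2 (4 equiv), NiCl2 (2 mol %), N-[2-((4S)-4-isopropyl-4,5-dihydrooxazol-2-yl)-6-methylphenyl]methanesulfonamide, Et3N, THF, 25 °C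
Reagents that add atoms: none
Why: Nozaki–Hiyama–Kishi coupling, in which zerovalent nickel inserts into the alkenyl triflate and the alkenyl group passes to chromium and adds to the aldehyde (esters, epoxide and free hydroxyls tolerated); the chiral sulfonamide on chromium directs Si-face addition (8R), matched with the 1,3-anti preference of the β-acyloxy aldehyde.

Step 16
Reactants: 24 coupled epoxide
Product: 26 target [(1R,3S,4R,5S,6S,8R,10R)-5β,10-bis(angeloyloxy)bisabol-7(14)-ene-3α,4β,6β,8,11-pentol], via desilylated epoxide 25 (not isolated)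
Conditions: HClO4 (0.5 M aq.), THF, 0 → 25 °C
Reagents that add atoms: water O
Why: Acid-catalysed epoxide hydrolysis under Fürst–Plattner (trans-diaxial) control, with water attacking secondary C3 from the α face with inversion (attack at C4 is disfavoured by the adjacent acyloxy group and would need a boat-like path), gives the 3α,4β-diol while the same acid removes the C11 silyl ether.

## Compound list

1 | (S)-(+)-carvone | C=C(C)[C@H]1CC=C(C)C(=O)C1 | starting material
2 | lithium dienolate of 1 (C5–O, C5=C6) | C=C(C)[C@H]1CC=C(C)C([O-])=C1.[Li+] | intermediate (not isolated)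
3 | triethylsilyl dienol ether of 1 | C=C(C)[C@H]1CC=C(C)C(O[Si](CC)(CC)CC)=C1 | intermediate (not isolated)
4 | 6α-(triethylsilyloxy)carvone, (5R,6R) | C=C(C)[C@H]1CC=C(C)C(=O)[C@@H]1O[Si](CC)(CC)CC | intermediate
5 | 5β-hydroxy-6α-(triethylsilyloxy) allylic alcohol, (1R,5R,6R) | C=C(C)[C@H]1CC=C(C)[C@@H](O)[C@@H]1O[Si](CC)(CC)CC | intermediate
6 | 3β,4β-epoxy-5β-ol (6α-OSiEt3, 1β-isopropenyl) | C=C(C)[C@H]1C[C@H]2O[C@@]2(C)[C@@H](O)[C@@H]1O[Si](CC)(CC)CC | intermediate
7 | 5β-angelate of 6 | C=C(C)[C@H]1C[C@H]2O[C@@]2(C)[C@@H](OC(=O)/C(C)=C\C)[C@@H]1O[Si](CC)(CC)CC | intermediate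
8 | ozonide (1,2,4-trioxolane) of 7, mixture at the trioxolane carbon | CC3(OCOO3)[C@H]1C[C@H]2O[C@@]2(C)[C@@H](OC(=O)/C(C)=C\C)[C@@H]1O[Si](CC)(CC)CC | intermediate (not isolated)
9 | methyl ketone (1β-acetyl) | CC(=O)[C@H]1C[C@H]2O[C@@]2(C)[C@@H](OC(=O)/C(C)=C\C)[C@@H]1O[Si](CC)(CC)CC | intermediate
10 | potassium enolate of 9 (terminal) | C=C([O-])[C@H]1C[C@H]2O[C@@]2(C)[C@@H](OC(=O)/C(C)=C\C)[C@@H]1O[Si](CC)(CC)CC.[K+] | intermediate (not isolated)
11 | alkenyl triflate, 6α-OSiEt3 | C=C(OS(=O)(=O)C(F)(F)F)[C@H]1C[C@H]2O[C@@]2(C)[C@@H](OC(=O)/C(C)=C\C)[C@@H]1O[Si](CC)(CC)CC | intermediate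
12 | alkenyl triflate, 6α-alcohol | C=C(OS(=O)(=O)C(F)(F)F)[C@H]1C[C@H]2O[C@@]2(C)[C@@H](OC(=O)/C(C)=C\C)[C@@H]1O | intermediate
13 | alkenyl triflate, 6-ketone | C=C(OS(=O)(=O)C(F)(F)F)[C@H]1C[C@H]2O[C@@]2(C)[C@@H](OC(=O)/C(C)=C\C)C1=O | intermediate
14 | alkenyl triflate, 6β-alcohol | C=C(OS(=O)(=O)C(F)(F)F)[C@H]1C[C@H]2O[C@@]2(C)[C@@H](OC(=O)/C(C)=C\C)[C@H]1O | intermediate
15 | 2-methylbut-3-en-2-ol | C=CC(C)(C)O | starting material
16 | triethyl[(2-methylbut-3-en-2-yl)oxy]silane | C=CC(C)(C)O[Si](CC)(CC)CC | intermediate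
17 | ozonide of 16 | CC(C)(O[Si](CC)(CC)CC)C1OCOO1 | intermediate (not isolated)
18 | 2-methyl-2-(triethylsilyloxy)propanal | CC(C)(O[Si](CC)(CC)CC)C=O | intermediate
19 | diisopinocampheylborinate ester of 20 | C=CC[C@@H](OB([C@H]1C[C@H]2C[C@@H]([C@@H]1C)C2(C)C)[C@H]1C[C@H]2C[C@@H]([C@@H]1C)C2(C)C)C(C)(C)O[Si](CC)(CC)CC | intermediate (not isolated)
20 | (3R)-2-methyl-2-(triethylsilyloxy)hex-5-en-3-ol | C=CC[C@@H](O)C(C)(C)O[Si](CC)(CC)CC | intermediate
21 | (3R)-2-methyl-2-(triethylsilyloxy)hex-5-en-3-yl (2Z)-2-methylbut-2-enoate | C=CC[C@@H](OC(=O)/C(C)=C\C)C(C)(C)O[Si](CC)(CC)CC | intermediate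
22 | ozonide of 21, mixture at the trioxolane carbon | C1(OCOO1)C[C@@H](OC(=O)/C(C)=C\C)C(C)(C)O[Si](CC)(CC)CC | intermediate (not isolated)
23 | (3R)-4-methyl-1-oxo-4-(triethylsilyloxy)pentan-3-yl (2Z)-2-methylbut-2-enoate | O=CC[C@@H](OC(=O)/C(C)=C\C)C(C)(C)O[Si](CC)(CC)CC | intermediate
24 | coupled epoxide (8R,10R; 3β,4β-epoxide; 11-OSiEt3) | C=C([C@H](O)C[C@@H](OC(=O)/C(C)=C\C)C(C)(C)O[Si](CC)(CC)CC)[C@H]1C[C@H]2O[C@@]2(C)[C@@H](OC(=O)/C(C)=C\C)[C@H]1O | intermediate
25 | desilylated epoxide (11-OH, 3β,4β-epoxide) | C=C([C@H](O)C[C@@H](OC(=O)/C(C)=C\C)C(C)(C)O)[C@H]1C[C@H]2O[C@@]2(C)[C@@H](OC(=O)/C(C)=C\C)[C@H]1O | intermediate (not isolated)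
26 | CNP0108485.1, (1R,3S,4R,5S,6S,8R,10R) | C=C([C@H](O)C[C@@H](OC(=O)/C(C)=C\C)C(C)(C)O)[C@H]1C[C@H](O)[C@@](C)(O)[C@@H](OC(=O)/C(C)=C\C)[C@H]1O | target

## Step count and risks

Total steps: 16 (steps 1–9 ring fragment, 10–14 side-chain aldehyde, 15 coupling, 16 final).
Longest linear sequence: 11 steps (1–9, 15, 16) from (S)-carvone.

Three steps most likely to fail:

Step 9 (reduction of 13). The selectride may reduce the angelate, the lithium alkoxide may trigger acyl migration, or the 6α-alcohol may form. The fallback drops the oxidation–reduction pair and inverts C6 by displacement (Lattrell–Dax epimerisation), setting out from 12 and returning at 14. Alcohol 12 is treated with Tf2O and pyridine in CH2Cl2 at −20 °C to give the 6α-triflate F1. With Bu4NNO2 in MeCN at 25 °C, F1 suffers SN2 attack from the β face; the equatorial trans ester at C5 is the arrangement that favours this displacement, and the equatorial leaving group has no anti-periplanar hydrogen for elimination. This gives the 6β-nitrite ester F2, which is hydrolysed on aqueous work-up to 14.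

Step 15 (C8 configuration in the coupling). Ligand control may be weak with this triflate, or the sense may be wrong. The fallback sets C8 by ketone reduction instead, setting out from 14 and 23 and returning at 24. Coupling with CrCl2 and catalytic NiCl2 in DMSO without ligand gives 24 mixed with the 8S epimer F3. MnO2 in CH2Cl2 oxidises only the allylic C8 carbinol (the C6 carbinol is not allylic), converting the mixture into the single enone F4. Reduction with (S)-Me-CBS oxazaborolidine [(S)-1-methyl-3,3-diphenyltetrahydro-1H,3H-pyrrolo[1,2-c][1,3,2]oxazaborole] and catecholborane in toluene at −78 °C, with the alkenyl group as the large substituent, gives the 8R alcohol 24.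

Step 16 (final acid hydrolysis). The epoxide is of the slow-opening type, and the acid needed may transpose the allylic C8 carbinol or dehydrate the C11 carbinol. The fallback opens the epoxide before the side chain is present, setting out from 14 and returning at 26. Treating 14 with aqueous HClO4 in THF (more forcing conditions are tolerable here) gives the 3α,4β,6β-triol alkenyl triflate F5. Coupling F5 with 23 under the conditions of step 15 (free hydroxyls are tolerated) gives the 11-O-triethylsilyl ether F6. HF·pyridine with pyridine in THF at 0 °C then removes the silyl group to give 26.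

## Further compounds

F1 | step 9 | 6α-triflate of 12 | C=C(OS(=O)(=O)C(F)(F)F)[C@H]1C[C@H]2O[C@@]2(C)[C@@H](OC(=O)/C(C)=C\C)[C@@H]1OS(=O)(=O)C(F)(F)F
F2 | step 9 | 6β-nitrite ester (C6 inverted) | C=C(OS(=O)(=O)C(F)(F)F)[C@H]1C[C@H]2O[C@@]2(C)[C@@H](OC(=O)/C(C)=C\C)[C@H]1ON=O
F3 | step 15 | 8S epimer of 24 | C=C([C@@H](O)C[C@@H](OC(=O)/C(C)=C\C)C(C)(C)O[Si](CC)(CC)CC)[C@H]1C[C@H]2O[C@@]2(C)[C@@H](OC(=O)/C(C)=C\C)[C@H]1O
F4 | step 15 | C8 enone from 24 and F3 | C=C(C(=O)C[C@@H](OC(=O)/C(C)=C\C)C(C)(C)O[Si](CC)(CC)CC)[C@H]1C[C@H]2O[C@@]2(C)[C@@H](OC(=O)/C(C)=C\C)[C@H]1O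
F5 | step 16 | 3α,4β,6β-triol alkenyl triflate | C=C(OS(=O)(=O)C(F)(F)F)[C@H]1C[C@H](O)[C@@](C)(O)[C@@H](OC(=O)/C(C)=C\C)[C@H]1O
F6 | step 16 | 11-O-triethylsilyl ether of 26 | C=C([C@H](O)C[C@@H](OC(=O)/C(C)=C\C)C(C)(C)O[Si](CC)(CC)CC)[C@H]1C[C@H](O)[C@@](C)(O)[C@@H](OC(=O)/C(C)=C\C)[C@H]1O
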